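The data are simulated from invented constants, and the scatter is random.

The vessel is charged with 63 µM of free catalyst, so the choice for the next run is how much substrate goes in with it, and two earlier runs bear on that choice.

| setting | zeta | epsilon | Tuesday's | Sunday's | Wednesday's | Monday's |
|---|---|---|---|---|---|---|
| substrate | 0.010 M | 0.20 M | 0.012 M | 0.030 M | 0.10 M | 0.30 M |
| free catalyst | 63 µM | 63 µM | 63 µM | 63 µM | 63 µM | 63 µM |
| remark | run made earlier | run made earlier |  |  |  |  |
| time |  |  | 15 min | 15 min | 15 min | 15 min |

- zeta (time / min: product / %): 0.667: 3.9; 1.00: 6.1; 2.00: 12.5; 4.00: 23.6; 8.00: 41.9
- epsilon (time / min: product / %): 1.50: 0.8; 3.00: 4.2; 5.00: 5.9; 6.00: 6.8; 8.00: 9.4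

(readings scatter by 0.5 percentage points)

- a reading or a percentage of product counts all its forms, free or not
- the concentration of product that is asked is that of its free form alone
- "hardly changes" means that all values lie within two and a half points (for a concentration: within two and a half percent of the largest)

- [product] (only what is free in solution) at the end for Tuesday's, Sunday's, Wednesday's, Monday's, in this order
- how that number moves from the first to the last of them (hardly changes / rises, then falls / falls all the way / rises all the way / falls, then rises)

The epsilon run climbs nearly straight to 9.4% at 8.00 min, and its 20.0 times the charge of the zeta run gives 3.85 times the early amount per minute, so I treat high charges as zero-order. A constant rate integrates to a straight line, so Monday's flask should turn over 11.7% of its charge. I call this the straight-line share: epsilon's amount per minute, times the time, over the charge. It rests on one reading good to 0.5 percentage points, so it is an estimate with that reading's scatter, scaled up.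

For Wednesday's flask the share is 35.2%. For Sunday's flask it comes to 117%, more than the whole charge, so the line cannot hold there. Share times charge is the same amount for Wednesday's and Monday's flasks, so on my reckoning 3.00 times Wednesday's charge buys no more counted product. The readings count all forms, so free product can be that amount or less. I stop at Wednesday's charge and leave Monday's out.

The forecast differs from my equal amounts for Wednesday's and Monday's flasks: it gives 0.0076 M, 0.016 M, 0.0296 M and 0.037 M, a row that rises all the way, with the words “I assume simple saturation”.

The flasks give 0.00580 M, 0.00882 M, 0.00651 M and 0.00216 M: the row rises, then falls, turning at 0.042 M.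

    substrate + free catalyst ⇌ catalyst intermediate A (K = 240 M⁻¹, k = 24.0 M⁻¹ s⁻¹)
    catalyst intermediate A → catalyst intermediate B (k = 18.0 s⁻¹)
    catalyst intermediate B → free catalyst + product (k = 0.780 s⁻¹)
    substrate + product ⇌ idle adduct, settled at all times (K = 73.0 M⁻¹)

Counted product at the end stands at 12.6% in Monday's flask, where the straight-line share is 11.7%, and at 29.3% in Wednesday's flask, where it is 35.2%. Yet free product in Monday's flask is 0.720% of the charge, partly because substrate ties product up as idle adduct and partly because the reading comes at 15 min. Without that capture, Monday's free product is 12.7% of the charge; read at 150 min, it is 49.9%.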